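**Retrosynthetic overview**

- The strategy rests on ring B of the bicyclo[3.3.1]nonane (C1, C9, C5, C6, C7, C8; bridgeheads C1 and C5). Its C7 prenyl group and its C8 methyl/homoprenyl pair are read as the result of adding a dimethylallyl cation (at C7) and the enol carbon C1 (at C8) to opposite faces of a Z C7=C8 double bond.
- Key disconnection: the C7–prenyl and C1–C8 bonds are cut together, giving a dearomatised neryl/prenyl aroylphloroglucinol and dimethylallyl diphosphate; a prenyltransferase is to make both bonds in one operation.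
- The neryl dienone comes from dearomative C-nerylation of a symmetrical 3,5-diprenyl aroylphloroglucinol. The two prenyl-bearing carbons have enantiotopic faces, so the product is racemic and is resolved.
- The diprenyl benzophenone comes from phloroglucinol by Friedel–Crafts aroylation with 3-hydroxybenzoic acid and double C-prenylation.
- Ring order: ring A (C1–C5, C9) is the phloroglucinol ring, dearomatised in step 4; ring B is the only ring formed, in the last step.

Key step: step 6

**Remarks on the chemistry**

- Ring atoms carry the numbering of the target (C1, C5 bridgeheads; C9 bridging carbonyl; C2–C3–C4 the aroyl diketone bridge), also in the monocyclic precursors. Enolised triketones are drawn as one tautomer and their CIP labels refer to that tautomer.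
- The 3'-hydroxyl is carried unprotected, on the assumption that the ionised phloroglucinol nucleus reacts through carbon faster than a simple phenoxide reacts through oxygen.
- Dimethylallyl diphosphate is used as the purchased triammonium salt.
- A cyclising prenyltransferase variant that accepts the (S)-dienone is assumed to be found by screening.

**Route**

Step 1
Reactants: 1 phloroglucinol; 2 3-hydroxybenzoic acid
Product: 3 (3-hydroxyphenyl)(2,4,6-trihydroxyphenyl)methanone
Conditions: 1 (1.5 equiv), Eaton's reagent (P2O5 in MeSO3H), 70 °C; ice–water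
Reagents that add atoms: none
Why: Friedel–Crafts acylation: the acyl cation equivalent formed from 2 attacks the very electron-rich ring of 1 once, the ketone then deactivates the ring, and the hydroxyl of 2, not being ortho to the carbonyl, cannot close a xanthone.

Step 2
Reactants: 3 (3-hydroxyphenyl)(2,4,6-trihydroxyphenyl)methanone; 4 prenyl bromide (1-bromo-3-methylbut-2-ene)
Product: 5 (3-hydroxyphenyl)[2,4,6-trihydroxy-3,5-bis(3-methylbut-2-en-1-yl)phenyl]methanone
Conditions: 4 (2.1 equiv), 10% aq. KOH, 0 °C; then 1 M HCl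
Reagents that add atoms: none
Why: Phenoxide C-alkylation (SN2 at the primary allylic bromide): in water the phloroglucinolate reacts through its two free ring carbons, which are far more nucleophilic than the oxygen of the 3'-phenoxide, so the symmetrical 3,5-diprenyl compound should be the main product.

Step 3
Reactants: 6 nerol ((2Z)-3,7-dimethylocta-2,6-dien-1-ol)
Product: 7 neryl bromide ((2Z)-1-bromo-3,7-dimethylocta-2,6-diene)
Conditions: CBr4, PPh3, CH2Cl2, 0 °C; used fresh
Reagents that add atoms: carbon tetrabromide, BrC(Br)(Br)Br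
Why: Appel reaction: bromide displaces the alkoxyphosphonium group at the primary allylic carbon under neutral conditions, which should leave the Z alkene and the allylic position unchanged.

Step 4
Reactants: 5 (3-hydroxyphenyl)[2,4,6-trihydroxy-3,5-bis(3-methylbut-2-en-1-yl)phenyl]methanone; 7 neryl bromide
Product: 8 rac-6-[(2Z)-3,7-dimethylocta-2,6-dien-1-yl]-3,5-dihydroxy-4-(3-hydroxybenzoyl)-2,6-bis(3-methylbut-2-en-1-yl)cyclohexa-2,4-dien-1-one
Conditions: LiHMDS (4.2 equiv), THF, 0 °C; 7 (1.05 equiv), 0 °C → rt; 1 M HCl; under N2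
Reagents that add atoms: none
Why: Alkylative dearomatisation (SN2 C-alkylation of the phloroglucinol polyanion at a prenyl-bearing ring carbon, the aggregated lithium phenoxide oxygens being poor nucleophiles in THF): the two prenyl-bearing carbons have enantiotopic faces, so the new quaternary centre C5 forms as the racemate, and the Z alkene of 7 is kept.

Step 5
Reactants: 8 the racemic dienone
Product: 9 (6S)-6-[(2Z)-3,7-dimethylocta-2,6-dien-1-yl]-3,5-dihydroxy-4-(3-hydroxybenzoyl)-2,6-bis(3-methylbut-2-en-1-yl)cyclohexa-2,4-dien-1-one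
Conditions: preparative chiral SFC, amylose tris(3,5-dimethylphenylcarbamate) phase, CO2/MeOH with 0.1% HCO2H, 35 °C
Reagents that add atoms: none
Why: Resolution of enantiomers on a chiral stationary phase (no bond is made): the quaternary centre cannot epimerise, the acidic modifier keeps the enolised triketone in one protonation state, and the (S) enantiomer is to be identified by comparing its ECD spectrum with the calculated one.

Step 6
Reactants: 9 the (6S)-dienone; 10 dimethylallyl diphosphate (triammonium salt)
Product: 11 (1S,5S,7S,8S)-4-hydroxy-3-(3-hydroxybenzoyl)-8-methyl-8-(4-methylpent-3-en-1-yl)-1,5,7-tris(3-methylbut-2-en-1-yl)bicyclo[3.3.1]non-3-ene-2,9-dione (CNP0406274.1)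
Conditions: PPAP-cyclising aromatic prenyltransferase (UbiA type, variant selected on 9; yeast microsomes), 10 (3 equiv), MgCl2 (10 mM), Tris·HCl pH 7.5, 30 °C, dark, N2
Reagents that add atoms: none
Why: Proposed new method: the enzyme ionises the Mg2+-bound diphosphate of 10 to a dimethylallyl cation held against the C7=C8 bond of the neryl arm; C7 adds to it in the Markovnikov sense, and the tertiary C8 cation is taken on the opposite face of the former alkene by C1, the enol carbon between C9=O and C2–OH, so the C7–prenyl and C1–C8 bonds form in one anti addition. The closest known reaction type is the prenyltransferase-catalysed prenylation–cyclisation that closes the bicyclo[3.3.1]nonane core in the biosynthesis of polyprenylated acylphloroglucinols, which has not been shown for a neryl arm on a C3-aroyl substrate. Ring B (C1, C9, C5, C6, C7, C8) closes in the 6-endo-trig mode and must fold boat-like (C7 on the C9 side), because only then does the prenyl group, anti to the forming C1–C8 bond, end on the face of ring B that carries C2 and C4; a chair fold would give the C7,C8-bis-epimer. C1 is fixed by the (S) centre at C5, since the three-carbon tether reaches C1 only on the ring face that bears the neryl arm; C7 and C8 are fixed relative to each other by the Z geometry (anti addition puts the C7 prenyl and the C8 homoprenyl cis, the C8 methyl trans) and relative to the bridgeheads by the fold that the pocket imposes. The step needs one alkene of five, carbon C1 instead of C3 or an enol oxygen, and one fold: the substrate contributes the higher nucleophilicity of C1 (an alkyl-substituted diketone carbon, whereas C3 lies between three carbonyl groups), the (S) configuration that puts neryl and not the geminal prenyl on the cyclising face, and the Z alkene, and the active site has to supply the rest.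

**Compound list**

1 | phloroglucinol (benzene-1,3,5-triol) | Oc1cc(O)cc(O)c1 | starting material
2 | 3-hydroxybenzoic acid | O=C(O)c1cccc(O)c1 | starting material
3 | (3-hydroxyphenyl)(2,4,6-trihydroxyphenyl)methanone | O=C(c1cccc(O)c1)c1c(O)cc(O)cc1O | intermediate
4 | prenyl bromide (1-bromo-3-methylbut-2-ene) | CC(C)=CCBr | starting material
5 | (3-hydroxyphenyl)[2,4,6-trihydroxy-3,5-bis(3-methylbut-2-en-1-yl)phenyl]methanone | O=C(c1cccc(O)c1)c1c(O)c(CC=C(C)C)c(O)c(CC=C(C)C)c1O | intermediate
6 | nerol ((2Z)-3,7-dimethylocta-2,6-dien-1-ol) | CC(C)=CCC/C(C)=C\CO | starting material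
7 | neryl bromide ((2Z)-1-bromo-3,7-dimethylocta-2,6-diene) | CC(C)=CCC/C(C)=C\CBr | intermediate
8 | rac-6-[(2Z)-3,7-dimethylocta-2,6-dien-1-yl]-3,5-dihydroxy-4-(3-hydroxybenzoyl)-2,6-bis(3-methylbut-2-en-1-yl)cyclohexa-2,4-dien-1-one | CC(C)=CCC/C(C)=C\CC2(CC=C(C)C)C(=O)C(CC=C(C)C)=C(O)C(C(=O)c1cccc(O)c1)=C2O | intermediate
9 | (6S)-6-[(2Z)-3,7-dimethylocta-2,6-dien-1-yl]-3,5-dihydroxy-4-(3-hydroxybenzoyl)-2,6-bis(3-methylbut-2-en-1-yl)cyclohexa-2,4-dien-1-one | CC(C)=CCC/C(C)=C\C[C@]2(CC=C(C)C)C(=O)C(CC=C(C)C)=C(O)C(C(=O)c1cccc(O)c1)=C2O | intermediate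
10 | dimethylallyl diphosphate (used as triammonium salt) | CC(C)=CCOP(=O)(O)OP(=O)(O)O | starting material
11 | (1S,5S,7S,8S)-4-hydroxy-3-(3-hydroxybenzoyl)-8-methyl-8-(4-methylpent-3-en-1-yl)-1,5,7-tris(3-methylbut-2-en-1-yl)bicyclo[3.3.1]non-3-ene-2,9-dione | CC(C)=CCC[C@@]1(C)[C@@H](CC=C(C)C)C[C@]2(CC=C(C)C)C(=O)[C@@]1(CC=C(C)C)C(=O)C(C(=O)c1cccc(O)c1)=C2O | target

**Step count and risks**

Total step count: 6. Longest linear sequence: 5 steps (steps 1, 2, 4, 5, 6); step 3 is a one-step branch.

Steps most likely to fail: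

1. Step 6. The enzyme may not turn over 9, may pass the C8 cation to C3 or to an enol oxygen, may prenylate the geminal prenyl arm, or may fold ring B chair-like. The fallback uses known chemistry, a proton-initiated cation–enol closure on a side chain that already carries the C7 prenyl group, as known for lavandulyl-type dearomatised acylphloroglucinols. It sets out from 5 and returns at 11.
 - Purchased (E)-geranic acid (CC(C)=CCC/C(C)=C/C(=O)O) is coupled through its pivalic mixed anhydride with lithiated (R)-4-benzyloxazolidin-2-one to give (R)-4-benzyl-3-[(2E)-3,7-dimethylocta-2,6-dienoyl]oxazolidin-2-one F1.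
 - Deconjugative Evans alkylation of its sodium dienolate with 4 (NaHMDS, THF, −78 °C) should give (R)-4-benzyl-3-[(2R)-7-methyl-3-methylidene-2-(3-methylbut-2-en-1-yl)oct-6-enoyl]oxazolidin-2-one F2.
 - LiBH4 releases (2R)-7-methyl-3-methylidene-2-(3-methylbut-2-en-1-yl)oct-6-en-1-ol F3, which Tf2O and 2,6-lutidine (CH2Cl2, −78 °C) convert into (2R)-7-methyl-3-methylidene-2-(3-methylbut-2-en-1-yl)oct-6-en-1-yl trifluoromethanesulfonate F4.
 - Alkylative dearomatisation of 5 with F4 (LiHMDS, THF, −78 → 0 °C) gives, after chromatographic removal of the C5 epimer, (6S)-3,5-dihydroxy-4-(3-hydroxybenzoyl)-6-[(2S)-7-methyl-3-methylidene-2-(3-methylbut-2-en-1-yl)oct-6-en-1-yl]-2,6-bis(3-methylbut-2-en-1-yl)cyclohexa-2,4-dien-1-one F5.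
 - Formic acid at room temperature should protonate the 1,1-disubstituted alkene of F5, C1 captures the C8 cation, and 11 is separated by HPLC from its C8 epimer and from O-cyclised material.
 - In this variant C7 comes from the auxiliary and C1 follows from C5; C8 is not controlled.

2. Step 4. O-alkylation (at the 3'-oxygen or at the ring oxygens) and double alkylation may outrun C-alkylation at the prenyl-bearing carbon. The fallback masks the only hydroxyl outside the nucleus, so that only the phloroglucinol core is ionised. It sets out from 5 and returns at 8.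
 - TIPSCl and imidazole (DMF, 0 °C) should silylate the unhindered 3'-hydroxyl in preference to the three ring hydroxyls, each flanked by two ortho substituents, to give [2,4,6-trihydroxy-3,5-bis(3-methylbut-2-en-1-yl)phenyl]{3-[tri(propan-2-yl)silyloxy]phenyl}methanone F6.
 - Alkylation with 7 (LiHMDS 3.2 equiv, THF, 0 °C) gives rac-6-[(2Z)-3,7-dimethylocta-2,6-dien-1-yl]-3,5-dihydroxy-2,6-bis(3-methylbut-2-en-1-yl)-4-{3-[tri(propan-2-yl)silyloxy]benzoyl}cyclohexa-2,4-dien-1-one F7.
 - TBAF buffered with AcOH (THF, 0 °C) returns to 8.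

3. Step 2. Statistical mono-, di- and tri-alkylation together with O-prenylation of the 3'-phenoxide may leave little 5. The fallback carries the 3'-oxygen as a base-stable sulfonate through acylation and prenylation and unmasks it at the robust aromatic stage. It sets out from 2 and returns at 5.
 - TsCl in aqueous NaOH gives 3-[(4-methylbenzenesulfonyl)oxy]benzoic acid F8.
 - Oxalyl chloride with catalytic DMF gives 3-[(4-methylbenzenesulfonyl)oxy]benzoyl chloride F9.
 - Friedel–Crafts acylation of 1 (AlCl3, PhNO2, rt) gives 3-(2,4,6-trihydroxybenzoyl)phenyl 4-methylbenzenesulfonate F10.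
 - Prenylation with 4 (10% aq. KOH, 0 °C) gives 3-[2,4,6-trihydroxy-3,5-bis(3-methylbut-2-en-1-yl)benzoyl]phenyl 4-methylbenzenesulfonate F11.
 - KOH in MeOH–H2O at 60 °C under N2 cleaves the sulfonate and returns to 5.

**Further compounds**

F1 | step 6 | (R)-4-benzyl-3-[(2E)-3,7-dimethylocta-2,6-dienoyl]oxazolidin-2-one | CC(C)=CCC/C(C)=C/C(=O)N1[C@H](Cc2ccccc2)COC1=O
F2 | step 6 | (R)-4-benzyl-3-[(2R)-7-methyl-3-methylidene-2-(3-methylbut-2-en-1-yl)oct-6-enoyl]oxazolidin-2-one | C=C(CCC=C(C)C)[C@@H](CC=C(C)C)C(=O)N1[C@H](Cc2ccccc2)COC1=O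
F3 | step 6 | (2R)-7-methyl-3-methylidene-2-(3-methylbut-2-en-1-yl)oct-6-en-1-ol | C=C(CCC=C(C)C)[C@@H](CC=C(C)C)CO
F4 | step 6 | (2R)-7-methyl-3-methylidene-2-(3-methylbut-2-en-1-yl)oct-6-en-1-yl trifluoromethanesulfonate | C=C(CCC=C(C)C)[C@@H](CC=C(C)C)COS(=O)(=O)C(F)(F)F
F5 | step 6 | (6S)-3,5-dihydroxy-4-(3-hydroxybenzoyl)-6-[(2S)-7-methyl-3-methylidene-2-(3-methylbut-2-en-1-yl)oct-6-en-1-yl]-2,6-bis(3-methylbut-2-en-1-yl)cyclohexa-2,4-dien-1-one | C=C(CCC=C(C)C)[C@@H](CC=C(C)C)C[C@]2(CC=C(C)C)C(=O)C(CC=C(C)C)=C(O)C(C(=O)c1cccc(O)c1)=C2O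
F6 | step 4 | [2,4,6-trihydroxy-3,5-bis(3-methylbut-2-en-1-yl)phenyl]{3-[tri(propan-2-yl)silyloxy]phenyl}methanone | CC(C)[Si](Oc1cccc(c1)C(=O)c1c(O)c(CC=C(C)C)c(O)c(CC=C(C)C)c1O)(C(C)C)C(C)C
F7 | step 4 | rac-6-[(2Z)-3,7-dimethylocta-2,6-dien-1-yl]-3,5-dihydroxy-2,6-bis(3-methylbut-2-en-1-yl)-4-{3-[tri(propan-2-yl)silyloxy]benzoyl}cyclohexa-2,4-dien-1-one | CC(C)=CCC/C(C)=C\CC2(CC=C(C)C)C(=O)C(CC=C(C)C)=C(O)C(C(=O)c1cccc(O[Si](C(C)C)(C(C)C)C(C)C)c1)=C2O
F8 | step 2 | 3-[(4-methylbenzenesulfonyl)oxy]benzoic acid | Cc1ccc(cc1)S(=O)(=O)Oc1cccc(c1)C(=O)O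
F9 | step 2 | 3-[(4-methylbenzenesulfonyl)oxy]benzoyl chloride | Cc1ccc(cc1)S(=O)(=O)Oc1cccc(c1)C(Cl)=O
F10 | step 2 | 3-(2,4,6-trihydroxybenzoyl)phenyl 4-methylbenzenesulfonate | Cc1ccc(cc1)S(=O)(=O)Oc1cccc(c1)C(=O)c1c(O)cc(O)cc1O
F11 | step 2 | 3-[2,4,6-trihydroxy-3,5-bis(3-methylbut-2-en-1-yl)benzoyl]phenyl 4-methylbenzenesulfonate | Cc1ccc(cc1)S(=O)(=O)Oc1cccc(c1)C(=O)c1c(O)c(CC=C(C)C)c(O)c(CC=C(C)C)c1O
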